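**Retrosynthetic overview**
1. Target ⇐ acid hydrolysis of a 2-methoxyprop-2-yl peroxyketal (last step), preceded by lipase removal of a phenolic acetate; the coumaroyl ester ⇐ C1 alcohol + (E)-4-acetoxycinnamoyl chloride.
2. C8–OO bond ⇐ SN2 inversion of an (8R)-allylic mesylate by 2-methoxyprop-2-yl hydroperoxide; (8R)-alcohol ⇐ CBS reduction of the macrocyclic α-methylidene ketone.
3. The only ring that is built, the 11-membered carbocycle, ⇐ intramolecular Nozaki–Hiyama–Kishi closure (C7–C8) of a 2-iodoalkene aldehyde; the benzene ring is bought with p-coumaric acid.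
4. Open chain ⇐ BF3-promoted opening of an (R)-epoxide (fragment A) by a (Z)-alkenyllithium (fragment B), which fixes the (3Z)-olefin.
5. Fragment A ⇐ ketoreductase-catalysed asymmetric reduction of an α-chloroketone made from 3,3-dimethylglutaric anhydride (first stereocentre); fragment B ⇐ but-2-yn-1-ol + 1-(trimethylsilyl)propyne.

Assumption: the target is taken exactly as drawn, i.e. (1R,3Z,8S) with an (E)-4-hydroxycinnamoyl group. All macrocycles are numbered as in the target (C1 ester carbon, C3=C4 ring olefin, C7 methylidene carbon, C8 peroxide carbon, C10 gem-dimethyl carbon). The ketoreductase of step 5 is any Prelog-selective enzyme picked from a commercial screening panel.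

**Route**

Step 1
Reactants: 1 3,3-dimethylglutaric anhydride (4,4-dimethyloxane-2,6-dione)
Product: 2 4,4-dimethyloxan-2-one
Conditions: NaBH4, THF, 0 °C to rt; then aq. HCl
Reagents that add atoms: none
Why: Hydride reduction of one carbonyl of the symmetrical anhydride and acid-promoted lactonisation (anhydride-to-lactone reduction) give the δ-lactone with no regiochemical issue.

Step 2
Reactants: 2 4,4-dimethyloxan-2-one
Product: 3 5-hydroxy-N-methoxy-N,3,3-trimethylpentanamide
Conditions: MeNH(OMe)·HCl, AlMe3, CH2Cl2, 0 °C to rt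
Reagents that add atoms: N,O-dimethylhydroxylamine hydrochloride, CNOC.Cl
Why: Weinreb aminolysis of the lactone by the aluminium amide formed in the flask opens the ring to a hydroxy Weinreb amide that cannot over-react.

Step 3
Reactants: 3 5-hydroxy-N-methoxy-N,3,3-trimethylpentanamide
Product: 4 5-[(tert-butyldimethylsilyl)oxy]-N-methoxy-N,3,3-trimethylpentanamide
Conditions: TBSCl, imidazole, DMF, rt (crude 3 used at once)
Reagents that add atoms: tert-butyldimethylsilyl chloride, CC(C)(C)[Si](C)(C)Cl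
Why: Imidazole-promoted silylation caps the primary alcohol before it can relactonise and gives an ether stable to organolithiums, base and buffer.

Step 4
Reactants: 4 5-[(tert-butyldimethylsilyl)oxy]-N-methoxy-N,3,3-trimethylpentanamide
Product: 5 6-[(tert-butyldimethylsilyl)oxy]-1-chloro-4,4-dimethylhexan-2-one
Conditions: ICH2Cl, MeLi·LiBr, THF, −78 °C
Reagents that add atoms: chloroiodomethane, ClCI
Why: Chloromethyllithium made in the flask by iodine–lithium exchange adds once to the Weinreb amide (stable chelated tetrahedral intermediate) and gives the α-chloroketone on work-up.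

Step 5
Reactants: 5 6-[(tert-butyldimethylsilyl)oxy]-1-chloro-4,4-dimethylhexan-2-one
Product: 6 (2R)-6-[(tert-butyldimethylsilyl)oxy]-1-chloro-4,4-dimethylhexan-2-ol
Conditions: ketoreductase (NADPH-dependent alcohol dehydrogenase, Prelog-selective), NADP+ (cat.), i-PrOH, KH2PO4/K2HPO4 buffer pH 7, 30 °C
Reagents that add atoms: none
Why: In this enzymatic asymmetric ketone reduction the ketoreductase delivers hydride from NADPH (recycled by 2-propanol) to the Si face of the small-CH2Cl/large-alkyl ketone in the Prelog sense, which sets the first stereocentre as (R) in high ee.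

Step 6
Reactants: 6 (2R)-6-[(tert-butyldimethylsilyl)oxy]-1-chloro-4,4-dimethylhexan-2-ol
Product: 7 (2R)-2-{4-[(tert-butyldimethylsilyl)oxy]-2,2-dimethylbutyl}oxirane (fragment A)
Conditions: K2CO3, MeOH, rt
Reagents that add atoms: none
Why: Intramolecular Williamson etherification displaces chloride at the primary carbon, so the carbinol centre is not touched and stays (R).

Step 7
Reactants: 8 but-2-yn-1-ol
Product: 10 (2Z)-3-iodobut-2-en-1-ol, via alkenylalanate 9 (not isolated)
Conditions: NaAlH2(OCH2CH2OMe)2 (Red-Al), THF, 0 °C to rt; then I2, −78 °C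
Reagents that add atoms: iodine, II
Why: Hydroxyl-directed trans-hydroalumination puts aluminium on C3 cis to the CH2O group in a five-membered alanate, and iodinolysis with retention gives the (Z)-vinyl iodide.

Step 8
Reactants: 10 (2Z)-3-iodobut-2-en-1-ol
Product: 11 (2Z)-1-bromo-3-iodobut-2-ene
Conditions: PBr3, Et2O, 0 °C
Reagents that add atoms: phosphorus tribromide, BrP(Br)Br
Why: SN2 bromination of the primary allylic alcohol leaves the vinyl iodide and the olefin geometry unchanged.

Step 9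
Reactants: 11 (2Z)-1-bromo-3-iodobut-2-ene; 12 1-(trimethylsilyl)propyne
Product: 14 [(5Z)-6-iodohept-5-en-1-yn-1-yl]trimethylsilane (fragment B), via lithiated 1-(trimethylsilyl)propyne 13 (not isolated)
Conditions: 12, n-BuLi, THF, −78 °C; then 11, −78 to −20 °C
Reagents that add atoms: none
Why: Propargylic lithiation and SN2 alkylation by the primary allylic bromide (the silyl group suppresses allenyl coupling) build the 1,5-enyne with the Z geometry kept.

Step 10
Reactants: 14 [(5Z)-6-iodohept-5-en-1-yn-1-yl]trimethylsilane; 7 (2R)-2-{4-[(tert-butyldimethylsilyl)oxy]-2,2-dimethylbutyl}oxirane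
Product: 16 (5R,7Z)-1-[(tert-butyldimethylsilyl)oxy]-3,3,7-trimethyl-12-(trimethylsilyl)dodec-7-en-11-yn-5-ol, via alkenyllithium 15 (not isolated)
Conditions: 14, t-BuLi (2 equiv), Et2O, −78 °C; then 7, BF3·OEt2, −78 °C
Reagents that add atoms: none
Why: Iodine–lithium exchange with retention gives the (Z)-alkenyllithium, which opens the BF3-activated epoxide at its unsubstituted carbon (Lewis-acid-promoted epoxide opening), so the Z-trisubstituted olefin is fixed and the (R)-carbinol is carried over unchanged.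

Step 11
Reactants: 16 (5R,7Z)-1-[(tert-butyldimethylsilyl)oxy]-3,3,7-trimethyl-12-(trimethylsilyl)dodec-7-en-11-yn-5-ol
Product: 17 (5R,7Z)-1-[(tert-butyldimethylsilyl)oxy]-3,3,7-trimethyl-5-[(triisopropylsilyl)oxy]-12-(trimethylsilyl)dodec-7-en-11-yne
Conditions: TIPSOTf, 2,6-lutidine, CH2Cl2, −78 to 0 °C
Reagents that add atoms: triisopropylsilyl trifluoromethanesulfonate, CC(C)[Si](C(C)C)(C(C)C)OS(=O)(=O)C(F)(F)F
Why: Silylation with the silyl triflate protects the secondary alcohol as a TIPS ether that survives base, mild acid, chromium and the later peroxide displacement.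

Step 12
Reactants: 17 (5R,7Z)-1-[(tert-butyldimethylsilyl)oxy]-3,3,7-trimethyl-5-[(triisopropylsilyl)oxy]-12-(trimethylsilyl)dodec-7-en-11-yne
Product: 18 (5R,7Z)-1-[(tert-butyldimethylsilyl)oxy]-3,3,7-trimethyl-5-[(triisopropylsilyl)oxy]dodec-7-en-11-yne
Conditions: K2CO3, MeOH, rt
Reagents that add atoms: none
Why: Base-catalysed methanolysis of the alkynyl C–Si bond (protodesilylation) frees the terminal alkyne while both O-silyl ethers stay.

Step 13
Reactants: 18 (5R,7Z)-1-[(tert-butyldimethylsilyl)oxy]-3,3,7-trimethyl-5-[(triisopropylsilyl)oxy]dodec-7-en-11-yne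
Product: 20 (5R,7Z)-1-[(tert-butyldimethylsilyl)oxy]-11-iodo-3,3,7-trimethyl-5-[(triisopropylsilyl)oxy]dodeca-7,11-diene, via alkenylborane 19 (not isolated)
Conditions: B-I-9-BBN, pentane, −20 °C; then AcOH, 0 °C
Reagents that add atoms: B-iodo-9-borabicyclo[3.3.1]nonane, IB1C2CCCC1CCC2
Why: Regioselective syn-haloboration of the terminal alkyne (boron to the terminal carbon, iodine to the internal one) and protodeboronation with acetic acid give the 2-iodo-1-alkene, while alkenes and silyl ethers do not react at this temperature.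

Step 14
Reactants: 20 (5R,7Z)-1-[(tert-butyldimethylsilyl)oxy]-11-iodo-3,3,7-trimethyl-5-[(triisopropylsilyl)oxy]dodeca-7,11-diene
Product: 21 (5R,7Z)-11-iodo-3,3,7-trimethyl-5-[(triisopropylsilyl)oxy]dodeca-7,11-dien-1-ol
Conditions: pyridinium p-toluenesulfonate (cat.), MeOH, rt
Reagents that add atoms: none
Why: Acid-catalysed methanolysis removes the unhindered primary TBS ether selectively because the bulky secondary TIPS ether is cleaved far more slowly.

Step 15
Reactants: 21 (5R,7Z)-11-iodo-3,3,7-trimethyl-5-[(triisopropylsilyl)oxy]dodeca-7,11-dien-1-ol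
Product: 22 (5R,7Z)-11-iodo-3,3,7-trimethyl-5-[(triisopropylsilyl)oxy]dodeca-7,11-dienal
Conditions: Dess–Martin periodinane, CH2Cl2, rt
Reagents that add atoms: none
Why: Dess–Martin oxidation gives the aldehyde under neutral conditions without over-oxidation, and the aldehyde has no α-stereocentre to lose.

Step 16
Reactants: 22 (5R,7Z)-11-iodo-3,3,7-trimethyl-5-[(triisopropylsilyl)oxy]dodeca-7,11-dienal
Product: 23 (1R,3Z)-3,10,10-trimethyl-7-methylidene-1-[(triisopropylsilyl)oxy]cycloundec-3-en-8-ol (both C8 epimers)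
Conditions: CrCl2 (10 equiv), NiCl2 (2 mol %), DMSO/THF 3:1, rt, 2 mM, syringe-pump addition
Reagents that add atoms: none
Why: In this intramolecular Nozaki–Hiyama–Kishi coupling nickel inserts into the C–I bond, the alkenyl group passes to chromium and adds chemoselectively to the aldehyde at high dilution, which closes the 11-membered ring and creates the 2-methylidene carbinol as a C8 epimer mixture that the next two steps correct.

Step 17
Reactants: 23 (1R,3Z)-3,10,10-trimethyl-7-methylidene-1-[(triisopropylsilyl)oxy]cycloundec-3-en-8-ol (both C8 epimers)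
Product: 24 (1R,3Z)-3,10,10-trimethyl-7-methylidene-1-[(triisopropylsilyl)oxy]cycloundec-3-en-8-one
Conditions: Dess–Martin periodinane, CH2Cl2, 0 °C to rt
Reagents that add atoms: none
Why: Dess–Martin oxidation of the allylic alcohol erases the uncontrolled C8 centre and gives the α-methylidene ketone.

Step 18
Reactants: 24 (1R,3Z)-3,10,10-trimethyl-7-methylidene-1-[(triisopropylsilyl)oxy]cycloundec-3-en-8-one
Product: 25 (1R,3Z,8R)-3,10,10-trimethyl-7-methylidene-1-[(triisopropylsilyl)oxy]cycloundec-3-en-8-ol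
Conditions: (S)-Me-CBS oxazaborolidine (C18H20BNO, 0.5 equiv), catecholborane, toluene, −78 °C
Reagents that add atoms: none
Why: In this Corey–Bakshi–Shibata reduction the (S)-oxazaborolidine binds the ketone with the larger alkenyl (C7) side away from the catalyst and delivers hydride to give the (8R)-allylic alcohol under reagent control, and 1,2-reduction is favoured at low temperature.

Step 19
Reactants: 26 2,3-dimethylbut-2-ene
Product: 27 2-hydroperoxy-2-methoxypropane (2-methoxyprop-2-yl hydroperoxide)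
Conditions: O3, MeOH/CH2Cl2, −78 °C
Reagents that add atoms: ozone, [O-][O+]=O; methanol, CO
Why: Ozonolysis of the tetrasubstituted alkene in methanol traps the carbonyl oxide (Criegee intermediate) as the α-methoxy hydroperoxide.

Step 20
Reactants: 25 (1R,3Z,8R)-3,10,10-trimethyl-7-methylidene-1-[(triisopropylsilyl)oxy]cycloundec-3-en-8-ol; 27 2-hydroperoxy-2-methoxypropane
Product: 29 triisopropyl{[(1R,3Z,8S)-8-[(2-methoxypropan-2-yl)peroxy]-3,10,10-trimethyl-7-methylidenecycloundec-3-en-1-yl]oxy}silane, via mesylate 28 (not isolated)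
Conditions: Ms2O, Et3N, THF, −40 °C; then 27 (excess), CsOH·H2O, DMF, 0 °C
Reagents that add atoms: none
Why: The alcohol is activated as its mesylate and displaced by the caesium alkylperoxide in an SN2 reaction with inversion, which turns the (8R) C–O bond into the (8S) C–OO bond and brings in the peroxide already masked as a base-stable peroxyketal.

Step 21
Reactants: 29 triisopropyl{[(1R,3Z,8S)-8-[(2-methoxypropan-2-yl)peroxy]-3,10,10-trimethyl-7-methylidenecycloundec-3-en-1-yl]oxy}silane
Product: 30 (1R,3Z,8S)-8-[(2-methoxypropan-2-yl)peroxy]-3,10,10-trimethyl-7-methylidenecycloundec-3-en-1-ol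
Conditions: TBAF, AcOH (1:1), THF, rt
Reagents that add atoms: none
Why: Fluoride-mediated desilylation buffered with acetic acid removes the TIPS group without base-induced (Kornblum–DeLaMare) decomposition or acid hydrolysis of the peroxyketal.

Step 22
Reactants: 31 (2E)-3-(4-hydroxyphenyl)prop-2-enoic acid (p-coumaric acid)
Product: 32 (2E)-3-[4-(acetyloxy)phenyl]prop-2-enoic acid
Conditions: Ac2O, pyridine, rt; aqueous work-up
Reagents that add atoms: acetic anhydride, CC(=O)OC(C)=O
Why: O-Acetylation masks the phenol so that the acid can be turned into its chloride without self-acylation.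

Step 23
Reactants: 30 (1R,3Z,8S)-8-[(2-methoxypropan-2-yl)peroxy]-3,10,10-trimethyl-7-methylidenecycloundec-3-en-1-ol; 32 (2E)-3-[4-(acetyloxy)phenyl]prop-2-enoic acid
Product: 34 (1R,3Z,8S)-8-[(2-methoxypropan-2-yl)peroxy]-3,10,10-trimethyl-7-methylidenecycloundec-3-en-1-yl (2E)-3-[4-(acetyloxy)phenyl]prop-2-enoate, via acid chloride 33 (not isolated)
Conditions: 32, (COCl)2, N,N-dimethylformamide (cat.), CH2Cl2, 0 °C to rt; then 30, pyridine, 4-(dimethylamino)pyridine (cat.), CH2Cl2, 0 °C to rt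
Reagents that add atoms: none
Why: Acyl chloride formation and nucleophile-catalysed esterification acylate the C1 alcohol at oxygen, so C1 keeps its configuration, and the E-alkene and the peroxyketal are inert under the pyridine-buffered conditions.

Step 24
Reactants: 34 (1R,3Z,8S)-8-[(2-methoxypropan-2-yl)peroxy]-3,10,10-trimethyl-7-methylidenecycloundec-3-en-1-yl (2E)-3-[4-(acetyloxy)phenyl]prop-2-enoate
Product: 35 (1R,3Z,8S)-8-[(2-methoxypropan-2-yl)peroxy]-3,10,10-trimethyl-7-methylidenecycloundec-3-en-1-yl (2E)-3-(4-hydroxyphenyl)prop-2-enoate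
Conditions: lipase (Candida antarctica lipase B, immobilised), n-BuOH, t-BuOMe, 35 °C
Reagents that add atoms: none
Why: Lipase-catalysed transesterification (serine-hydrolase acyl transfer to butanol) cleaves only the unhindered phenolic acetate under neutral conditions and leaves the hindered secondary cinnamate, the peroxyketal and both stereocentres untouched.

Step 25
Reactants: 35 (1R,3Z,8S)-8-[(2-methoxypropan-2-yl)peroxy]-3,10,10-trimethyl-7-methylidenecycloundec-3-en-1-yl (2E)-3-(4-hydroxyphenyl)prop-2-enoate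
Product: 36 (1R,3Z,8S)-8-hydroperoxy-3,10,10-trimethyl-7-methylidenecycloundec-3-en-1-yl (2E)-3-(4-hydroxyphenyl)prop-2-enoate (CNP0208931.1)
Conditions: AcOH/THF/H2O 4:2:1, rt
Reagents that add atoms: none
Why: Mild acid hydrolysis of the mixed peroxyketal releases the free hydroperoxide without touching the ester, the phenol or the C–O bonds at C1 and C8, so (1R,8S) is kept.

**Compound list**
1 | 3,3-dimethylglutaric anhydride | CC1(C)CC(=O)OC(=O)C1 | starting material
2 | 4,4-dimethyloxan-2-one | CC1(C)CCOC(=O)C1 | intermediate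
3 | 5-hydroxy-N-methoxy-N,3,3-trimethylpentanamide | CON(C)C(=O)CC(C)(C)CCO | intermediate
4 | 5-[(tert-butyldimethylsilyl)oxy]-N-methoxy-N,3,3-trimethylpentanamide | CON(C)C(=O)CC(C)(C)CCO[Si](C)(C)C(C)(C)C | intermediate
5 | 6-[(tert-butyldimethylsilyl)oxy]-1-chloro-4,4-dimethylhexan-2-one | ClCC(=O)CC(C)(C)CCO[Si](C)(C)C(C)(C)C | intermediate
6 | (2R)-6-[(tert-butyldimethylsilyl)oxy]-1-chloro-4,4-dimethylhexan-2-ol | ClC[C@H](O)CC(C)(C)CCO[Si](C)(C)C(C)(C)C | intermediate
7 | (2R)-2-{4-[(tert-butyldimethylsilyl)oxy]-2,2-dimethylbutyl}oxirane (fragment A) | C1O[C@@H]1CC(C)(C)CCO[Si](C)(C)C(C)(C)C | intermediate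
8 | but-2-yn-1-ol | CC#CCO | starting material
9 | sodium 2,2-bis(2-methoxyethoxy)-3-methyl-2,5-dihydro-1,2-oxaluminol-2-uide (cyclic (Z)-alkenylalanate formed in the flask) | CC1=CCO[Al-]1(OCCOC)OCCOC.[Na+] | intermediate
10 | (2Z)-3-iodobut-2-en-1-ol | C/C(I)=C/CO | intermediate
11 | (2Z)-1-bromo-3-iodobut-2-ene | C/C(I)=C/CBr | intermediate
12 | 1-(trimethylsilyl)propyne | CC#C[Si](C)(C)C | starting material
13 | [3-(trimethylsilyl)prop-2-yn-1-yl]lithium (formed in the flask) | [Li]CC#C[Si](C)(C)C | intermediate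
14 | [(5Z)-6-iodohept-5-en-1-yn-1-yl]trimethylsilane (fragment B) | C/C(I)=C/CCC#C[Si](C)(C)C | intermediate
15 | [7-(trimethylsilyl)hept-2-en-6-yn-2-yl]lithium, Li in place of I with the geometry retained (formed in the flask) | C/C([Li])=C/CCC#C[Si](C)(C)C | intermediate
16 | (5R,7Z)-1-[(tert-butyldimethylsilyl)oxy]-3,3,7-trimethyl-12-(trimethylsilyl)dodec-7-en-11-yn-5-ol | C/C(=C/CCC#C[Si](C)(C)C)C[C@H](O)CC(C)(C)CCO[Si](C)(C)C(C)(C)C | intermediate
17 | (5R,7Z)-1-[(tert-butyldimethylsilyl)oxy]-3,3,7-trimethyl-5-[(triisopropylsilyl)oxy]-12-(trimethylsilyl)dodec-7-en-11-yne | C/C(=C/CCC#C[Si](C)(C)C)C[C@H](O[Si](C(C)C)(C(C)C)C(C)C)CC(C)(C)CCO[Si](C)(C)C(C)(C)C | intermediate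
18 | (5R,7Z)-1-[(tert-butyldimethylsilyl)oxy]-3,3,7-trimethyl-5-[(triisopropylsilyl)oxy]dodec-7-en-11-yne | C/C(=C/CCC#C)C[C@H](O[Si](C(C)C)(C(C)C)C(C)C)CC(C)(C)CCO[Si](C)(C)C(C)(C)C | intermediate
19 | 9-[(1Z,5Z,8R)-12-[(tert-butyldimethylsilyl)oxy]-2-iodo-6,10,10-trimethyl-8-[(triisopropylsilyl)oxy]dodeca-1,5-dien-1-yl]-9-borabicyclo[3.3.1]nonane (formed in the flask) | C/C(=C/CC/C(I)=C/B1C2CCCC1CCC2)C[C@H](O[Si](C(C)C)(C(C)C)C(C)C)CC(C)(C)CCO[Si](C)(C)C(C)(C)C | intermediate
20 | (5R,7Z)-1-[(tert-butyldimethylsilyl)oxy]-11-iodo-3,3,7-trimethyl-5-[(triisopropylsilyl)oxy]dodeca-7,11-diene | C/C(=C/CCC(I)=C)C[C@H](O[Si](C(C)C)(C(C)C)C(C)C)CC(C)(C)CCO[Si](C)(C)C(C)(C)C | intermediate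
21 | (5R,7Z)-11-iodo-3,3,7-trimethyl-5-[(triisopropylsilyl)oxy]dodeca-7,11-dien-1-ol | C/C(=C/CCC(I)=C)C[C@H](O[Si](C(C)C)(C(C)C)C(C)C)CC(C)(C)CCO | intermediate
22 | (5R,7Z)-11-iodo-3,3,7-trimethyl-5-[(triisopropylsilyl)oxy]dodeca-7,11-dienal | C/C(=C/CCC(I)=C)C[C@H](O[Si](C(C)C)(C(C)C)C(C)C)CC(C)(C)CC=O | intermediate
23 | (1R,3Z)-3,10,10-trimethyl-7-methylidene-1-[(triisopropylsilyl)oxy]cycloundec-3-en-8-ol (both C8 epimers) | C=C1CC/C=C(/C)C[C@H](O[Si](C(C)C)(C(C)C)C(C)C)CC(C)(C)CC1O | intermediate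
24 | (1R,3Z)-3,10,10-trimethyl-7-methylidene-1-[(triisopropylsilyl)oxy]cycloundec-3-en-8-one | C=C1CC/C=C(/C)C[C@H](O[Si](C(C)C)(C(C)C)C(C)C)CC(C)(C)CC1=O | intermediate
25 | (1R,3Z,8R)-3,10,10-trimethyl-7-methylidene-1-[(triisopropylsilyl)oxy]cycloundec-3-en-8-ol | C=C1CC/C=C(/C)C[C@H](O[Si](C(C)C)(C(C)C)C(C)C)CC(C)(C)C[C@H]1O | intermediate
26 | 2,3-dimethylbut-2-ene | CC(C)=C(C)C | starting material
27 | 2-hydroperoxy-2-methoxypropane | COC(C)(C)OO | intermediate
28 | (1R,3Z,8R)-3,10,10-trimethyl-7-methylidene-1-[(triisopropylsilyl)oxy]cycloundec-3-en-8-yl methanesulfonate (formed in the flask) | C=C1CC/C=C(/C)C[C@H](O[Si](C(C)C)(C(C)C)C(C)C)CC(C)(C)C[C@H]1OS(C)(=O)=O | intermediate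
29 | triisopropyl{[(1R,3Z,8S)-8-[(2-methoxypropan-2-yl)peroxy]-3,10,10-trimethyl-7-methylidenecycloundec-3-en-1-yl]oxy}silane | C=C1CC/C=C(/C)C[C@H](O[Si](C(C)C)(C(C)C)C(C)C)CC(C)(C)C[C@@H]1OOC(C)(C)OC | intermediate
30 | (1R,3Z,8S)-8-[(2-methoxypropan-2-yl)peroxy]-3,10,10-trimethyl-7-methylidenecycloundec-3-en-1-ol | C=C1CC/C=C(/C)C[C@H](O)CC(C)(C)C[C@@H]1OOC(C)(C)OC | intermediate
31 | (2E)-3-(4-hydroxyphenyl)prop-2-enoic acid (p-coumaric acid) | OC(=O)/C=C/c1ccc(O)cc1 | starting material
32 | (2E)-3-[4-(acetyloxy)phenyl]prop-2-enoic acid | CC(=O)Oc1ccc(/C=C/C(=O)O)cc1 | intermediate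
33 | (2E)-3-[4-(acetyloxy)phenyl]prop-2-enoyl chloride (formed in the flask) | CC(=O)Oc1ccc(/C=C/C(=O)Cl)cc1 | intermediate
34 | (1R,3Z,8S)-8-[(2-methoxypropan-2-yl)peroxy]-3,10,10-trimethyl-7-methylidenecycloundec-3-en-1-yl (2E)-3-[4-(acetyloxy)phenyl]prop-2-enoate | C=C1CC/C=C(/C)C[C@H](OC(=O)/C=C/c2ccc(OC(C)=O)cc2)CC(C)(C)C[C@@H]1OOC(C)(C)OC | intermediate
35 | (1R,3Z,8S)-8-[(2-methoxypropan-2-yl)peroxy]-3,10,10-trimethyl-7-methylidenecycloundec-3-en-1-yl (2E)-3-(4-hydroxyphenyl)prop-2-enoate | C=C1CC/C=C(/C)C[C@H](OC(=O)/C=C/c2ccc(O)cc2)CC(C)(C)C[C@@H]1OOC(C)(C)OC | intermediate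
36 | (1R,3Z,8S)-8-hydroperoxy-3,10,10-trimethyl-7-methylidenecycloundec-3-en-1-yl (2E)-3-(4-hydroxyphenyl)prop-2-enoate | C=C1CC/C=C(/C)C[C@H](OC(=O)/C=C/c2ccc(O)cc2)CC(C)(C)C[C@@H]1OO | target

**Step count and risks**

Total step count: 25. Longest linear sequence: 20 steps (1–6, 10–18, 20, 21, 23–25).

Step 16 (ring closure) may fail through oligomerisation or no closure because of medium-ring strain. The fallback is a nickel-catalysed reductive alkyne–aldehyde macrocyclisation that needs no vinyl iodide. It sets out from 18: acid methanolysis of the primary TBS ether (pyridinium p-toluenesulfonate, MeOH) gives (5R,7Z)-3,3,7-trimethyl-5-[(triisopropylsilyl)oxy]dodec-7-en-11-yn-1-ol F1, and Dess–Martin oxidation gives (5R,7Z)-3,3,7-trimethyl-5-[(triisopropylsilyl)oxy]dodec-7-en-11-ynal F2. Slow addition of F2 to Ni(cod)2, the bulky carbene 1,3-bis(2,6-diisopropylphenyl)-4,5-diphenylimidazol-2-ylidene and Et3SiH in THF joins the internal alkyne carbon to the aldehyde and gives triethyl{[(1R,3Z)-3,10,10-trimethyl-7-methylidene-1-[(triisopropylsilyl)oxy]cycloundec-3-en-8-yl]oxy}silane F3. Selective methanolysis of the triethylsilyl ether (pyridinium p-toluenesulfonate, MeOH, 0 °C) comes back to the route at 23.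

Step 18 (reagent-controlled reduction inside a conformationally biased macrocycle) may give low or reversed facial selectivity. The fallback skips the oxidation–reduction pair and corrects C8 by inversion. It sets out from 23: chromatography separates 25 from its epimer (1R,3Z,8S)-3,10,10-trimethyl-7-methylidene-1-[(triisopropylsilyl)oxy]cycloundec-3-en-8-ol F4. Mitsunobu esterification of F4 (4-nitrobenzoic acid, PPh3, diisopropyl azodicarboxylate) gives with inversion (1R,3Z,8R)-3,10,10-trimethyl-7-methylidene-1-[(triisopropylsilyl)oxy]cycloundec-3-en-8-yl 4-nitrobenzoate F5, and methanolysis (K2CO3, MeOH) comes back to the route at 25.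

Step 20 (SN2 of a secondary allylic mesylate by the peroxide anion) may be diverted to SN2′ attack at the methylidene carbon or to elimination. The fallback gives up the stereospecific displacement and forms the C–OO bond under ionising, silver-assisted conditions, with stereochemistry then resting on chromatography. It sets out from 25: mesylation and LiBr give {[(1R,3Z,8S)-8-bromo-3,10,10-trimethyl-7-methylidenecycloundec-3-en-1-yl]oxy}triisopropylsilane F6. Treatment of F6 with silver trifluoroacetate CF3CO2Ag and 27 in Et2O at 0 °C gives 29 together with its epimer triisopropyl{[(1R,3Z,8R)-8-[(2-methoxypropan-2-yl)peroxy]-3,10,10-trimethyl-7-methylidenecycloundec-3-en-1-yl]oxy}silane F7, which is removed by chromatography; the route is rejoined at 29.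

**Further compounds**
F1 | step 16 | (5R,7Z)-3,3,7-trimethyl-5-[(triisopropylsilyl)oxy]dodec-7-en-11-yn-1-ol | C/C(=C/CCC#C)C[C@H](O[Si](C(C)C)(C(C)C)C(C)C)CC(C)(C)CCO
F2 | step 16 | (5R,7Z)-3,3,7-trimethyl-5-[(triisopropylsilyl)oxy]dodec-7-en-11-ynal | C/C(=C/CCC#C)C[C@H](O[Si](C(C)C)(C(C)C)C(C)C)CC(C)(C)CC=O
F3 | step 16 | triethyl{[(1R,3Z)-3,10,10-trimethyl-7-methylidene-1-[(triisopropylsilyl)oxy]cycloundec-3-en-8-yl]oxy}silane (both C8 epimers) | C=C1CC/C=C(/C)C[C@H](O[Si](C(C)C)(C(C)C)C(C)C)CC(C)(C)CC1O[Si](CC)(CC)CC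
F4 | step 18 | (1R,3Z,8S)-3,10,10-trimethyl-7-methylidene-1-[(triisopropylsilyl)oxy]cycloundec-3-en-8-ol | C=C1CC/C=C(/C)C[C@H](O[Si](C(C)C)(C(C)C)C(C)C)CC(C)(C)C[C@@H]1O
F5 | step 18 | (1R,3Z,8R)-3,10,10-trimethyl-7-methylidene-1-[(triisopropylsilyl)oxy]cycloundec-3-en-8-yl 4-nitrobenzoate | C=C1CC/C=C(/C)C[C@H](O[Si](C(C)C)(C(C)C)C(C)C)CC(C)(C)C[C@H]1OC(=O)c2ccc(cc2)[N+](=O)[O-]
F6 | step 20 | {[(1R,3Z,8S)-8-bromo-3,10,10-trimethyl-7-methylidenecycloundec-3-en-1-yl]oxy}triisopropylsilane | C=C1CC/C=C(/C)C[C@H](O[Si](C(C)C)(C(C)C)C(C)C)CC(C)(C)C[C@@H]1Br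
F7 | step 20 | triisopropyl{[(1R,3Z,8R)-8-[(2-methoxypropan-2-yl)peroxy]-3,10,10-trimethyl-7-methylidenecycloundec-3-en-1-yl]oxy}silane | C=C1CC/C=C(/C)C[C@H](O[Si](C(C)C)(C(C)C)C(C)C)CC(C)(C)C[C@H]1OOC(C)(C)OC
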